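## Retrosynthetic overview

- The target comes from global desilylation of a fully silylated flavanone. Rings A and B are bought as arenes, and ring C is formed last.
- Ring C comes from one formal [4+2] union of a protected 3,4-dihydroxybenzaldehyde (which supplies C2 and O1) with a dearomatised ring A diene. C2–C3 and O1–C8a are made together, and loss of methanol then restores aromatic ring A.
- Enabling feature: in ring A the C5 hydroxyl is para to the alkyl-bearing C8, and C8a lies between C8 and the acyl-bearing C4a. Oxidising a C8a-unsubstituted resorcinol ketone to its 4-methoxycyclohexa-2,5-dienone makes C4a=C8a a true enone bond, β to both C5=O and C4=O. Joined to the enol silane C3=C4, this bond is the diene retron of the 2,3-dihydropyran-4-one ring C, so O1 arrives with the aldehyde.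
- The ring A ketone comes from 4-bromoresorcinol by three regiodefined metalations (C8 prenyl, C6 prenyl, C4a acetyl). The first prenyl group is converted into the (R)-allylic alcohol (Shi epoxidation, epoxide isomerisation) before the second is introduced.

Key step: step 13

Abbreviations: MOM = methoxymethyl, TBS = tert-butyldimethylsilyl, TES = triethylsilyl, TMS = trimethylsilyl, prenyl = 3-methylbut-2-enyl. Flavanone numbering (O1, C2, C3, C4, C4a, C5 to C8, C8a) is used for ring A carbons in the explanations.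

Assumption: the sense of induction of the chromium catalyst is extrapolated from its reactions with simple aldehydes, where the (1S,2R) ligand should leave the Si face of the aldehyde open. If the sense proves opposite, the (1R,2S) ligand is used.

## Route

Step 1
Reactants: 1 4-bromobenzene-1,3-diol (4-bromoresorcinol)
Product: 2 1-bromo-2,4-bis(methoxymethoxy)benzene
Conditions: MOMCl, iPr2NEt, CH2Cl2, 0 °C → rt
Reagents that add atoms: chloromethyl methyl ether, COCCl
Why: Base-mediated O-alkylation (Williamson-type acetal protection) caps both phenols as MOM ethers, which survive organolithium reagents and later direct the ortho-metalations.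

Step 2
Reactants: 2 1-bromo-2,4-bis(methoxymethoxy)benzene
Product: 4 2,4-bis(methoxymethoxy)-1-prenylbenzene, via aryllithium 3 (not isolated)
Conditions: n-BuLi, THF, −78 °C; CuBr·SMe2 (10 mol %), prenyl bromide, −78 °C → rt
Reagents that add atoms: prenyl bromide, CC(C)=CCBr
Why: Bromine–lithium exchange places the carbanion unambiguously on the carbon that becomes C8, and copper-catalysed SN2 allylation with the primary allylic bromide should give the linear prenylarene.

Step 3
Reactants: 4 2,4-bis(methoxymethoxy)-1-prenylbenzene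
Product: 5 (3R)-3-{[2,4-bis(methoxymethoxy)phenyl]methyl}-2,2-dimethyloxirane
Conditions: D-fructose-derived Shi ketone (30 mol %), Oxone (2KHSO5·KHSO4·K2SO4), K2CO3, Bu4NHSO4 (cat.), MeCN–dimethoxymethane/aq. Na2B4O7 buffer, 0 °C
Reagents that add atoms: potassium peroxymonosulfate (oxidant in Oxone), [K+].[O-]S(=O)(=O)OO
Why: Shi asymmetric epoxidation, in which the chiral dioxirane formed in situ transfers oxygen through a spiro transition state to the face of the only (trisubstituted) alkene that gives the (R)-epoxide, sets the side-chain stereocentre.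

Step 4
Reactants: 5 (3R)-3-{[2,4-bis(methoxymethoxy)phenyl]methyl}-2,2-dimethyloxirane
Product: 6 (2R)-1-[2,4-bis(methoxymethoxy)phenyl]-3-methylbut-3-en-2-ol
Conditions: Al(OiPr)3 (0.5 equiv, promoter), toluene, 100 °C
Reagents that add atoms: none
Why: In this aluminium-alkoxide-promoted isomerisation of an epoxide to an allylic alcohol the C–O bond at the tertiary carbon breaks with loss of a methyl proton, so the secondary C–O bond and its (R) configuration are not touched.

Step 5
Reactants: 6 (2R)-1-[2,4-bis(methoxymethoxy)phenyl]-3-methylbut-3-en-2-ol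
Product: 7 TBS ether of 6
Conditions: TBSCl, imidazole, DMF, rt
Reagents that add atoms: tert-butyldimethylsilyl chloride, CC(C)(C)[Si](C)(C)Cl
Why: Standard silyl ether protection masks the secondary alcohol in a form that tolerates n-BuLi and is removed by fluoride at the end.

Step 6
Reactants: 7 TBS ether of 6
Product: 9 TBS ether of (2R)-1-[2,4-bis(methoxymethoxy)-3-prenylphenyl]-3-methylbut-3-en-2-ol, via aryllithium 8 (not isolated)
Conditions: n-BuLi, THF, 0 °C; CuBr·SMe2 (10 mol %), prenyl bromide, −78 °C → rt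
Reagents that add atoms: prenyl bromide, CC(C)=CCBr
Why: Directed ortho-metalation takes the ring position flanked by both MOM ethers (future C6), and copper-catalysed allylation brings in the second prenyl group only after the first has been oxidised, so the two side chains never have to be told apart.

Step 7
Reactants: 9 TBS ether of (2R)-1-[2,4-bis(methoxymethoxy)-3-prenylphenyl]-3-methylbut-3-en-2-ol
Product: 11 1-{5-[(2R)-2-(TBS-oxy)-3-methylbut-3-enyl]-2,4-bis(methoxymethoxy)-3-prenylphenyl}ethanone, via aryllithium 10 (not isolated)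
Conditions: n-BuLi, TMEDA, THF, −20 °C; MeC(O)N(OMe)Me, −78 → 0 °C; H2O
Reagents that add atoms: N-methoxy-N-methylacetamide, CC(=O)N(C)OC
Why: A second directed ortho-metalation can only take the last C–H next to a MOM ether (future C4a), because the other free position (future C8a) is meta to both oxygens, and the Weinreb ketone synthesis stops at the methyl ketone.

Step 8
Reactants: 11 1-{5-[(2R)-2-(TBS-oxy)-3-methylbut-3-enyl]-2,4-bis(methoxymethoxy)-3-prenylphenyl}ethanone
Product: 13 1-{5-[(2R)-2-(TBS-oxy)-3-methylbut-3-enyl]-2,4-dihydroxy-3-prenylphenyl}ethanone, via bis(trimethylsilyl) ether 12 (not isolated)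
Conditions: TMSOTf, 2,2′-bipyridyl, MeCN, 0 °C → rt; then H2O, rt
Reagents that add atoms: none
Why: Silyl-triflate/2,2′-bipyridyl cleavage of aromatic MOM ethers runs through the aryl silyl ethers under almost neutral conditions, which should spare the TBS ether and avoid acid-induced chroman formation of the ortho-prenylphenols.

Step 9
Reactants: 13 1-{5-[(2R)-2-(TBS-oxy)-3-methylbut-3-enyl]-2,4-dihydroxy-3-prenylphenyl}ethanone
Product: 14 1-{4-(TBS-oxy)-5-[(2R)-2-(TBS-oxy)-3-methylbut-3-enyl]-2-hydroxy-3-prenylphenyl}ethanone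
Conditions: TBSCl (1.2 equiv), imidazole, DMF, rt
Reagents that add atoms: tert-butyldimethylsilyl chloride, CC(C)(C)[Si](C)(C)Cl
Why: This is a chemoselective silylation, because the hydroxyl next to the acetyl group is tied up in an intramolecular hydrogen bond and only the other phenol (future O7) should react.

Step 10
Reactants: 14 1-{4-(TBS-oxy)-5-[(2R)-2-(TBS-oxy)-3-methylbut-3-enyl]-2-hydroxy-3-prenylphenyl}ethanone
Product: 15 2-acetyl-5-(TBS-oxy)-4-[(2R)-2-(TBS-oxy)-3-methylbut-3-enyl]-4-methoxy-6-prenylcyclohexa-2,5-dien-1-one (both epimers at the ring carbon bearing methoxy)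
Conditions: PhI(OAc)2, NaHCO3, CH2Cl2–MeOH, 0 °C, short reaction time
Reagents that add atoms: methanol, CO
Why: In this oxidative dearomatisation of a para-alkylphenol with a trivalent iodine reagent, well known for 4-alkylresorcinol monoethers, methanol is captured para to the phenol oxygen at the carbon bearing the side chain, and the new quaternary centre, formed as both epimers, is erased in step 13.

Step 11
Reactants: 15 2-acetyl-5-(TBS-oxy)-4-[(2R)-2-(TBS-oxy)-3-methylbut-3-enyl]-4-methoxy-6-prenylcyclohexa-2,5-dien-1-one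
Product: 16 5-(TBS-oxy)-4-[(2R)-2-(TBS-oxy)-3-methylbut-3-enyl]-4-methoxy-6-prenyl-2-[1-(TES-oxy)ethenyl]cyclohexa-2,5-dien-1-one
Conditions: TESOTf, Et3N, CH2Cl2, −78 °C
Reagents that add atoms: triethylsilyl trifluoromethanesulfonate, CC[Si](CC)(CC)OS(=O)(=O)C(F)(F)F
Why: Soft enolisation with a silyl triflate and an amine converts the only enolisable carbonyl group, the methyl ketone, into its enol silane without touching the non-enolisable dienone.

Step 12
Reactants: 17 3,4-dihydroxybenzaldehyde
Product: 18 3,4-bis(TBS-oxy)benzaldehyde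
Conditions: TBSCl, imidazole, DMF, rt
Reagents that add atoms: tert-butyldimethylsilyl chloride, CC(C)(C)[Si](C)(C)Cl
Why: Standard bis-silylation protects the catechol with groups that are inert to mild Lewis acids and fall in the same final fluoride step as all the others.

Step 13
Reactants: 16 5-(TBS-oxy)-4-[(2R)-2-(TBS-oxy)-3-methylbut-3-enyl]-4-methoxy-6-prenyl-2-[1-(TES-oxy)ethenyl]cyclohexa-2,5-dien-1-one; 18 3,4-bis(TBS-oxy)benzaldehyde
Product: 21 (2S)-2-[3,4-bis(TBS-oxy)phenyl]-7-(TBS-oxy)-8-[(2R)-2-(TBS-oxy)-3-methylbut-3-enyl]-5-hydroxy-6-prenylchroman-4-one, via cycloadduct 19 (not isolated), via diketone 20 (not isolated)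
Conditions: 18 (1.5 equiv), [Cr(L)Cl] (10 mol %; L = dianion of (1S,2R)-1-{[3-(1-adamantyl)-2-hydroxy-5-methylbenzylidene]amino}indan-2-ol), 4 Å molecular sieves, t-BuOMe, rt, slow addition of 16; then camphorsulfonic acid (10 mol %), moist CH2Cl2, 0 °C
Reagents that add atoms: none
Why: Proposed new method: the trivalent chromium Lewis acid binds the aldehyde oxygen of 18, and the push–pull diene C3=C4(OTES)–C4a=C8a of 16 adds across the C=O group in a polarity-matched, strongly asynchronous [4+2] event in which the enol-silane terminus C3 bonds to the carbonyl carbon (C2) and the carbonyl oxygen (O1) bonds to C8a, the β-carbon of both the C5 dienone carbonyl and the latent C4 ketone; its stepwise limit is a Mukaiyama aldol addition followed by an oxa-Michael addition. The closest known reaction types are the chromium–Schiff-base-catalysed hetero-Diels–Alder reaction of 2-silyloxy-1,3-dienes with aldehydes and the conjugate addition of oxygen nucleophiles to p-quinol ethers with rearomatisation, and only their merger on a 2-(1-silyloxyvinyl)cyclohexa-2,5-dienone is new. Ring C is the only ring closed, either within the six-membered cycloaddition array or, in the stepwise limit, by 6-endo-trig attack of O1 on C8a. Acid then hydrolyses the enol silane of 19 to diketone 20, which enolises towards C5 and loses the doubly allylic C8 methoxy group together with the C8a hydrogen, so ring A rearomatises irreversibly while the C2–O1 bond is never broken. C2 is the only lasting new stereocentre and is set by the catalyst, whose (1S,2R)-aminoindanol ligand should leave the Si face of the bound aldehyde open, whereas the centres at C8 and C8a are erased, so both C8 epimers of 16 and both endo and exo approaches converge on (2S)-21. The step needs the aldehyde rather than a second dienone to be the electrophile and needs O1 to attack C8a only: the first is secured by preferential Lewis-acid binding of the unhindered aldehyde, by the quaternary C8 that shields C8a from intermolecular attack and by slow addition of 16, the second by C8a being the only acceptor carbon at six-ring distance, and the isolated alkenes and silyl ethers are inert to the catalyst.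

Step 14
Reactants: 21 (2S)-2-[3,4-bis(TBS-oxy)phenyl]-7-(TBS-oxy)-8-[(2R)-2-(TBS-oxy)-3-methylbut-3-enyl]-5-hydroxy-6-prenylchroman-4-one
Product: 22 (2S)-2-(3,4-dihydroxyphenyl)-5,7-dihydroxy-8-[(2R)-2-hydroxy-3-methylbut-3-enyl]-6-prenylchroman-4-one (CNP0322081.2)
Conditions: HF·pyridine, pyridine, THF, 0 °C → rt
Reagents that add atoms: none
Why: Global fluoride-mediated desilylation under mildly acidic, buffered conditions removes all four TBS groups while avoiding both the base-induced retro-oxa-Michael ring opening that would epimerise C2 and the strong acid that would cyclise the prenyl and allylic alcohol groups onto the phenols.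

## Compound list

1 | 4-bromobenzene-1,3-diol | Oc1ccc(Br)c(O)c1 | starting material
2 | 1-bromo-2,4-bis(methoxymethoxy)benzene | COCOc1ccc(Br)c(OCOC)c1 | intermediate
3 | [2,4-bis(methoxymethoxy)phenyl]lithium | [Li]c1ccc(OCOC)cc1OCOC | intermediate
4 | 2,4-bis(methoxymethoxy)-1-prenylbenzene | CC(C)=CCc1ccc(OCOC)cc1OCOC | intermediate
5 | (3R)-3-{[2,4-bis(methoxymethoxy)phenyl]methyl}-2,2-dimethyloxirane | CC1(C)[C@H](O1)Cc2ccc(OCOC)cc2OCOC | intermediate
6 | (2R)-1-[2,4-bis(methoxymethoxy)phenyl]-3-methylbut-3-en-2-ol | C=C(C)[C@H](O)Cc1ccc(OCOC)cc1OCOC | intermediate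
7 | TBS ether of 6 | C=C(C)[C@H](O[Si](C)(C)C(C)(C)C)Cc1ccc(OCOC)cc1OCOC | intermediate
8 | 7 lithiated between the two MOM ethers | C=C(C)[C@H](O[Si](C)(C)C(C)(C)C)Cc1ccc(OCOC)c([Li])c1OCOC | intermediate
9 | TBS ether of (2R)-1-[2,4-bis(methoxymethoxy)-3-prenylphenyl]-3-methylbut-3-en-2-ol | C=C(C)[C@H](O[Si](C)(C)C(C)(C)C)Cc1ccc(OCOC)c(CC=C(C)C)c1OCOC | intermediate
10 | 9 lithiated at the last position next to a MOM ether | C=C(C)[C@H](O[Si](C)(C)C(C)(C)C)Cc1cc([Li])c(OCOC)c(CC=C(C)C)c1OCOC | intermediate
11 | 1-{5-[(2R)-2-(TBS-oxy)-3-methylbut-3-enyl]-2,4-bis(methoxymethoxy)-3-prenylphenyl}ethanone | C=C(C)[C@H](O[Si](C)(C)C(C)(C)C)Cc1cc(C(C)=O)c(OCOC)c(CC=C(C)C)c1OCOC | intermediate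
12 | 2,4-bis(TMS-oxy) analogue of 11 | C=C(C)[C@H](O[Si](C)(C)C(C)(C)C)Cc1cc(C(C)=O)c(O[Si](C)(C)C)c(CC=C(C)C)c1O[Si](C)(C)C | intermediate
13 | 1-{5-[(2R)-2-(TBS-oxy)-3-methylbut-3-enyl]-2,4-dihydroxy-3-prenylphenyl}ethanone | C=C(C)[C@H](O[Si](C)(C)C(C)(C)C)Cc1cc(C(C)=O)c(O)c(CC=C(C)C)c1O | intermediate
14 | 1-{4-(TBS-oxy)-5-[(2R)-2-(TBS-oxy)-3-methylbut-3-enyl]-2-hydroxy-3-prenylphenyl}ethanone | C=C(C)[C@H](O[Si](C)(C)C(C)(C)C)Cc1cc(C(C)=O)c(O)c(CC=C(C)C)c1O[Si](C)(C)C(C)(C)C | intermediate
15 | 2-acetyl-5-(TBS-oxy)-4-[(2R)-2-(TBS-oxy)-3-methylbut-3-enyl]-4-methoxy-6-prenylcyclohexa-2,5-dien-1-one (ring C4 epimers) | C=C(C)[C@H](O[Si](C)(C)C(C)(C)C)CC1(OC)C=C(C(C)=O)C(=O)C(CC=C(C)C)=C1O[Si](C)(C)C(C)(C)C | intermediate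
16 | TES enol ether of 15 (2-[1-(TES-oxy)ethenyl]dienone, ring C4 epimers) | C=C(C)[C@H](O[Si](C)(C)C(C)(C)C)CC1(OC)C=C(C(=C)O[Si](CC)(CC)CC)C(=O)C(CC=C(C)C)=C1O[Si](C)(C)C(C)(C)C | intermediate
17 | 3,4-dihydroxybenzaldehyde | O=Cc1ccc(O)c(O)c1 | starting material
18 | 3,4-bis(TBS-oxy)benzaldehyde | O=Cc1ccc(O[Si](C)(C)C(C)(C)C)c(O[Si](C)(C)C(C)(C)C)c1 | intermediate
19 | (2S)-cycloadduct: 8-methoxy-4-(TES-oxy)-2,3,8,8a-tetrahydrochromen-5-one carrying all substituents of 21 (epimers at C8 and C8a) | C=C(C)[C@H](O[Si](C)(C)C(C)(C)C)CC1(OC)C2O[C@H](c3ccc(O[Si](C)(C)C(C)(C)C)c(O[Si](C)(C)C(C)(C)C)c3)CC(O[Si](CC)(CC)CC)=C2C(=O)C(CC=C(C)C)=C1O[Si](C)(C)C(C)(C)C | intermediate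
20 | (2S)-4,5-diketone from hydrolysis of 19 (epimers at C4a, C8 and C8a) | C=C(C)[C@H](O[Si](C)(C)C(C)(C)C)CC1(OC)C2O[C@H](c3ccc(O[Si](C)(C)C(C)(C)C)c(O[Si](C)(C)C(C)(C)C)c3)CC(=O)C2C(=O)C(CC=C(C)C)=C1O[Si](C)(C)C(C)(C)C | intermediate
21 | (2S)-2-[3,4-bis(TBS-oxy)phenyl]-7-(TBS-oxy)-8-[(2R)-2-(TBS-oxy)-3-methylbut-3-enyl]-5-hydroxy-6-prenylchroman-4-one | C=C(C)[C@H](O[Si](C)(C)C(C)(C)C)Cc1c(O[Si](C)(C)C(C)(C)C)c(CC=C(C)C)c(O)c2c1O[C@H](c1ccc(O[Si](C)(C)C(C)(C)C)c(O[Si](C)(C)C(C)(C)C)c1)CC2=O | intermediate
22 | (2S)-2-(3,4-dihydroxyphenyl)-5,7-dihydroxy-8-[(2R)-2-hydroxy-3-methylbut-3-enyl]-6-prenylchroman-4-one | C=C(C)[C@H](O)Cc1c(O)c(CC=C(C)C)c(O)c2c1O[C@H](c1ccc(O)c(O)c1)CC2=O | target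

## Step count

- Total steps: 14.
- Longest linear sequence: 13 (steps 1 to 11, 13 and 14).

## Steps most likely to fail

**Step 13 (Proposed new method).**
- What may go wrong:
  - The cycloaddition may be sluggish, because an electron-rich aldehyde meets a diene whose nucleophilicity is damped by the dienone.
  - The diene may condense with itself by intermolecular Mukaiyama–Michael addition.
  - Facial selectivity at the aldehyde may be poor.
- Fallback: it sets out from 14 and comes back to the route at 20. The two bond formations are separated, and each is run as a known reaction. Ketone 14 is silylated twice (TMSOTf, Et3N, CH2Cl2, 0 °C) to the aryl TMS ether enol silane F1. A catalytic enantioselective Mukaiyama aldol addition of F1 to 18 then gives the (S)-aldol F2. The conditions are SiCl4 activated by a chiral bisphosphoramide, using the enantiomer that opens the Si face of the aldehyde, in CH2Cl2 at −78 °C, with an aqueous KF/NaHCO3 work-up that also frees the chelated phenol. Oxidative dearomatisation of F2 (PhI(OAc)2, NaHCO3, CH2Cl2–MeOH, 0 °C) gives the p-quinol methyl ether F3. Its secondary hydroxyl adds to C8a in an intramolecular oxa-Michael reaction to give diketone 20, and camphorsulfonic acid completes the passage to 21 as in step 13.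

**Step 10.**
- What may go wrong:
  - Ligand exchange of the hydrogen-bonded phenol at iodine may be slow.
  - Methanol may add in conjugate fashion to the newly formed, doubly activated enone, causing premature rearomatisation.
  - The silyl group that becomes a vinylogous silyl ester may be lost by solvolysis.
- Fallback: it sets out from 14 and comes back at 21. The nucleophilic alcohol solvent is given up, and the leaving group at C8 is built afterwards. PhI(OAc)2 in aqueous MeCN at 0 °C captures water and gives the p-quinol F4. Excess TESOTf/Et3N (CH2Cl2, −78 °C) silylates the tertiary hydroxyl and forms the enol silane in one operation, giving the bis(TES) diene F5. Diene F5 takes the place of 16 under the conditions of step 13. It passes through the cycloadduct F6 and the diketone F7, which loses triethylsilanol from C8 instead of methanol to give 21.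

**Step 7.**
- What may go wrong: metalation at the benzylic–allylic CH2 of the prenyl group or at the allylic carbinol position may compete with ring metalation, and conversion at the hindered ring position may be incomplete.
- Fallback: it sets out from 9 and comes back at 13. The carbanion route is replaced by a photo-Fries rearrangement. Both MOM ethers of 9 are cleaved as in step 8 (TMSOTf, 2,2′-bipyridyl, then H2O), through the bis(TMS) ether F8, to the resorcinol F9. The less hindered hydroxyl, which has only one ortho substituent, is acetylated selectively (Ac2O, 1 equiv, pyridine, 0 °C) to the monoacetate F10. Irradiation (254 nm, degassed cyclohexane) moves the acetyl group to the only free ortho position, the other ortho and the para positions being blocked, and gives 13 directly.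

## Further compounds

F1 | step 13 | aryl TMS ether and TMS enol ether of 14 | C=C(C)[C@H](O[Si](C)(C)C(C)(C)C)Cc1cc(C(=C)O[Si](C)(C)C)c(O[Si](C)(C)C)c(CC=C(C)C)c1O[Si](C)(C)C(C)(C)C
F2 | step 13 | (3S)-3-[3,4-bis(TBS-oxy)phenyl]-3-hydroxy-1-{4-(TBS-oxy)-5-[(2R)-2-(TBS-oxy)-3-methylbut-3-enyl]-2-hydroxy-3-prenylphenyl}propan-1-one | C=C(C)[C@H](O[Si](C)(C)C(C)(C)C)Cc1cc(C(=O)C[C@H](O)c2ccc(O[Si](C)(C)C(C)(C)C)c(O[Si](C)(C)C(C)(C)C)c2)c(O)c(CC=C(C)C)c1O[Si](C)(C)C(C)(C)C
F3 | step 13 | p-quinol methyl ether of F2 (4-methoxycyclohexa-2,5-dienone, ring C4 epimers) | C=C(C)[C@H](O[Si](C)(C)C(C)(C)C)CC1(OC)C=C(C(=O)C[C@H](O)c2ccc(O[Si](C)(C)C(C)(C)C)c(O[Si](C)(C)C(C)(C)C)c2)C(=O)C(CC=C(C)C)=C1O[Si](C)(C)C(C)(C)C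
F4 | step 10 | 2-acetyl-5-(TBS-oxy)-4-[(2R)-2-(TBS-oxy)-3-methylbut-3-enyl]-4-hydroxy-6-prenylcyclohexa-2,5-dien-1-one | C=C(C)[C@H](O[Si](C)(C)C(C)(C)C)CC1(O)C=C(C(C)=O)C(=O)C(CC=C(C)C)=C1O[Si](C)(C)C(C)(C)C
F5 | step 10 | 4-(TES-oxy)-2-[1-(TES-oxy)ethenyl] analogue of 16 | C=C(C)[C@H](O[Si](C)(C)C(C)(C)C)CC1(O[Si](CC)(CC)CC)C=C(C(=C)O[Si](CC)(CC)CC)C(=O)C(CC=C(C)C)=C1O[Si](C)(C)C(C)(C)C
F6 | step 10 | (2S)-cycloadduct of F5 and 18 (8-TES-oxy analogue of 19) | C=C(C)[C@H](O[Si](C)(C)C(C)(C)C)CC1(O[Si](CC)(CC)CC)C2O[C@H](c3ccc(O[Si](C)(C)C(C)(C)C)c(O[Si](C)(C)C(C)(C)C)c3)CC(O[Si](CC)(CC)CC)=C2C(=O)C(CC=C(C)C)=C1O[Si](C)(C)C(C)(C)C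
F7 | step 10 | (2S)-4,5-diketone from F6 (8-TES-oxy analogue of 20) | C=C(C)[C@H](O[Si](C)(C)C(C)(C)C)CC1(O[Si](CC)(CC)CC)C2O[C@H](c3ccc(O[Si](C)(C)C(C)(C)C)c(O[Si](C)(C)C(C)(C)C)c3)CC(=O)C2C(=O)C(CC=C(C)C)=C1O[Si](C)(C)C(C)(C)C
F8 | step 7 | bis(TMS) ether of F9 | C=C(C)[C@H](O[Si](C)(C)C(C)(C)C)Cc1ccc(O[Si](C)(C)C)c(CC=C(C)C)c1O[Si](C)(C)C
F9 | step 7 | 4-[(2R)-2-(TBS-oxy)-3-methylbut-3-enyl]-2-prenylbenzene-1,3-diol | C=C(C)[C@H](O[Si](C)(C)C(C)(C)C)Cc1ccc(O)c(CC=C(C)C)c1O
F10 | step 7 | 4-[(2R)-2-(TBS-oxy)-3-methylbut-3-enyl]-3-hydroxy-2-prenylphenyl acetate | C=C(C)[C@H](O[Si](C)(C)C(C)(C)C)Cc1ccc(OC(C)=O)c(CC=C(C)C)c1O
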